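Time at the hot temperature is where I start with these flasks, which share one recipe and differ in how the charges go in and in when the heat comes.

    electrophile + nucleophile → acid set free + target (k1 = 1.6 M⁻¹ min⁻¹, Ea1 = 49.0 kJ mol⁻¹)
    nucleophile + acid set free ⇌ protonated nucleophile, settled at all times (K2 = 1.8 × 10⁵ M⁻¹, ΔH2 = −86.0 kJ mol⁻¹)
    acid set free + free base ⇌ salt of the base (K3 = 1.2 × 10⁶ M⁻¹, k3 = 7.7 M⁻¹ min⁻¹, Ea3 = 55.0 kJ mol⁻¹, ΔH3 = −49.0 kJ mol⁻¹)
    target ⇌ isomer of the product (K4 = 29, k4 = 0.043 min⁻¹, Ea4 = 116 kJ mol⁻¹, ΔH4 = 24.0 kJ mol⁻¹)
    crystals ⇌ target, rate k5*(cs5 - [target]) while solid is left; crystals form when [target] > cs5 (cs5 = 1.2 mM, k5 = 1.6 min⁻¹)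
    electrophile + acid set free → side product (k6 = 0.34 M⁻¹ min⁻¹, Ea6 = 76.0 kJ mol⁻¹)
    (constants at 70 °C)

| setting | oak | ash | elm | maple |
|---|---|---|---|---|
| electrophile | 44 mM (fed, over 50 min) | 44 mM (fed, over 50 min) | 44 mM | 44 mM |
| free base | 22.0 mM | 22.0 mM | 22.0 mM (fed, over 50 min) | 22.0 mM |
| protonated nucleophile | 88.0 mM | 88.0 mM | 88.0 mM | 88.0 mM |
| time | 1.5 h | 1.5 h | 1.5 h | 1.5 h |
| remark | the addition at 30 °C, then warmed to 70 °C; the feed brings no volume worth counting | all else is in the flask from the start; the feed brings no volume worth counting | all else is in the flask from the start; the feed brings no volume worth counting | everything together at the start |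
| temperature |  | 70 °C | 70 °C | 70 °C |

- which flask leads in share of target in target plus isomer of the product ("all alike" within 1.5 percentage points) (oak / ash / elm / maple / all alike)
- share of target in target plus isomer of the product at the end, oak
- share of target in target plus isomer of the product at the end, ash
- share of target in target plus isomer of the product at the end, elm
- share of target in target plus isomer of the product at the end, maple

- what is said of target includes crystals
- crystals is a solid; its amount is given per volume of the solution
- constants are those at 70 °C; use the activation energies and enthalpies for any other temperature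

Two extreme versions of the flask can be solved in the head, and both concern the last link, target going over into isomer of the product. Under pure kinetic control nothing has isomerised and the share stands at 100%. Under full thermodynamic control the pair has reached its balance, so the share is the floor, one part in one plus the equilibrium constant, 3.33%, and this floor is the zero of my scale.

Between the extremes the pair relaxes with the sum of its forward and backward constants, the relaxation rate λ, 0.0445 min⁻¹, a half-life of 15.6 min. Since this step is first order, the amount made cancels from a share, provided c(target) stays under 1.2 mM and no crystals form.

What matters is the age of the target. If it is made at a steady pace over a hot time, and x is λ times that time, then the part of the span above the floor that survives is the mean of the decay curve: one minus e to the minus x, divided by x.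

For maple x is 4.00, which gives 27.0%.

For oak, the isomerisation at 30 °C has a constant of 2.012 × 10⁻⁴ min⁻¹, so over the feed it reaches an x of 0.0101, far smaller than the 1.78 of the hot remainder. The making constant there is 10.4% of its hot value, so I start the clock of oak at the warming and get 48.5%, higher than maple.

Ash and elm run hot for the whole 1.5 h with one charge fed over 50 min, and I place them between these two without a figure of their own.

The forecast names oak as leader, and its shares stand in the table beside mine and beside what the simulation gives. It holds that “crystals barely form and give no protection”. My maple figure stands above its own.

| flask | my rule | forecast | simulation |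
|---|---|---|---|
| oak | 48.5% | 47% | 47.9% |
| ash | between | 31% | 30.2% |
| elm | between | 29% | 28.9% |
| maple | 27.0% | 25.5% | 25.4% |

The simulation has oak in the lead. In maple the relaxation half-life, 0.260 h, is shorter than the run of 1.5 h. At the end of maple, target is made at 0.985 of the rate at which it is used, and crystals stand at 0%.

In the repeat of maple at 95 °C, λ rises from 0.0445 min⁻¹ to 0.693 min⁻¹ and the floor falls to 1.91%, so the rule gives 3.48%. That flask gives 2.41%, with free base down to 0.216% of its charge.

Its constants are made up, and the outcome is calculated.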